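Qd and Qj both leave Qg, each at its rate constant times cQg, so throughout a run the Qd made (Qf counted) stands to the Qj made as 91 min⁻¹ to 6.0 × 10⁻⁴ min⁻¹: this is the turnover number, the Qd made per Qa lost to Qj, 1.52 × 10⁵.

    Qb + Qa ⇌ Qg (K1 = 850 M⁻¹, k1 = 58000 M⁻¹ min⁻¹)
    Qg → Qa + Qd (k2 = 91 min⁻¹)
    Qc + Qa ⇌ Qh (K3 = 8.7 M⁻¹, k3 = 72000 M⁻¹ min⁻¹)
    Qh → Qa + Qe (k4 = 38 min⁻¹)
    Qg → Qj (k5 = 6.0 × 10⁻⁴ min⁻¹)
    Qd ⇌ Qf (K6 = 32, k6 = 0.0023 min⁻¹)

in all of them: Qb 0.050 M; Qc 1.00 equiv; Qa 0.0015 mol%

| charge | time |
|---|---|
| alpha | 10 h |
| theta | 12 h |

1. which of these there is most of at the end, counted by the Qb in it, alpha (Qf / Qb / Qg / Qd)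
2. which of these there is most of at the end, counted by the Qb in it, theta (Qf / Qb / Qg / Qd)
3. the largest of these amounts at the end, in percent of the Qb charged, alpha
4. the largest of these amounts at the end, in percent of the Qb charged, theta

The charge asks 66700 turnovers of each Qa, fewer than the turnover number, so the Qb lost reaches the whole charge with 44.0% of the Qa gone to Qj. What we must count, then, is the Qj formed by the asked time.

Qj grows with cQg, so we need the share of live catalyst sitting as Qg, the resting state. The steady-state constant for Qb is 0.00275 M, well below cQb at the start, and the one for Qc is 0.115 M. With equal charges of Qb and Qc, Qg holds 92.7% of the live catalyst at the start.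

We hold that share. Qj then reaches 28.4% of the Qa in alpha and 33.0% in theta. Multiplying by the turnover number and the loading, the Qb used is 64.6% in alpha and 75.1% in theta.

Qd relaxes towards Qf at 0.00237 min⁻¹. Under a steady feed, the share of the product still standing as Qd is 53.3% in alpha and 47.9% in theta.

We commit to Qb at 35.4% for alpha, and Qf at 39.1% for theta.

The weak link is the held share, since cQb falls, and the alpha lead over Qd at 34.4% is thin. Reforged for alpha, the share at the end is 81.8%, and the mean of start and end is 87.3%. That leaves 38.7% of the Qb in alpha, with the order unchanged.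

The forecast names Qb at 37.8% for alpha and Qf at 38.5% for theta, holding that “The catalyst sits almost entirely as Qg”. Its alpha figure stands above our committed one.

The flask gives Qb at 37.8% in alpha and Qf at 38.5% in theta. In alpha, 27.4% of the charged Qa stands as Qj at 10.0 h. The turnover number makes that 62.2% of the Qb used, and the flask has 62.2% gone. A neighbouring flask is theta with Qa cut to 6.0 × 10⁻⁴ mol%, and it has 32.6% of its Qa as Qj at 12.0 h. By the same turnover number that means 29.7% of its Qb used, and its Qb left stands at 70%.

The rate constants are made up; the run is a simulation.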